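## Structural features

The target is built on a pyrrole (ring A: N4, C3, C2, C1, C9a) fused through N4–C9a to an azepane (ring C: N4, C5 to C9, C9a) and through C1–C9a to a cyclohexane (ring B: C9a, C1, C12, C11, C10, C9). Ring B carries a cis-fused α-methyl-γ-lactone (ring D: O on C11, carbonyl C14, C13 with methyl C15, C12) and an ethyl group (C16–C17) on C10, and C3 carries a second α-methyl-γ-lactone (ring E: C18, C19, C20 with methyl C22, carbonyl C21). There are seven stereocentres: C9, C10, C11 and C12 are contiguous on ring B with their four hydrogens on one face (9S,10R,11R,12S), C13 (S) sits directly on C12, and C18 (R) and C20 (S) are trans on ring E. The fragile points are the electron-rich trialkylpyrrole (acid, oxidants), the ionisable C18–O bond next to it, the lactone α-centres C13 and C20 (base), and C9, which can epimerise in any precursor in which C9a is a carbonyl or imine carbon. The real difficulty is the all-cis tetrad on ring B, where the C8 chain, the ethyl group, the lactone oxygen and the C13 branch crowd one face and must be related to C13. The key step uses the fact that this all-cis pattern is what an endo [4+2] adduct gives when the diene C9=C9a–C1=C12 (C8 and C13 both outside) meets a cis-locked ring dienophile. Cyclobutenone supplies C10, C11, C16 and C17; its carbonyl later becomes the C11 oxygen and its other two carbons the ethyl group.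

## Logic of the disconnections

35 is opened at N4–C3 and N4–C9a to give 32. The pyrrole is the most sensitive unit and is therefore made last. Because the nitrogen is already tethered to C9, one condensation sequence closes rings A and C together. The forward step must unmask the amine and condense twice without enolising C9 or C18, hence buffered weak acid.

32 is cut at C1–C2 into 22 and 30. C1 of 22 is the nucleophilic enecarbamate carbon left by the cycloaddition, and an α-keto radical from 30 can be joined to it without base. This spares both lactones and the acidic C18–H, which a ketone-enolate alkylation with an α-bromoketone would not. The forward step needs water to capture the cation at C9a faster than C9–H is lost.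

30 goes back through 27, 26 and 24 to 23 by removing C2 (diazomethane carbon) and the C20 methyl. C18 comes from the chiral pool, and C20 is set trans to it on a simple lactone rather than on the finished bis-lactone. The demand is a trans-selective enolate methylation that leaves C18–H alone.

22 is taken back through 20 to 19 by cleaving the O11–C14 acyl bond and returning C14 to a silyl-protected primary alcohol. C14 must survive the hydride steps, so it is carried at the alcohol level. The forward oxidation has to prefer the primary alcohol and tolerate the enecarbamate.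

19 is traced through 17, 16 and 15 to 14. The ethyl group is read as a reduced aldehyde, the aldehyde as a lactol, and the lactone as the product of oxygen insertion into C11–C17 of a cyclobutanone. Passing through the lactol and its hydrazone avoids a 1,4-diol monosulfonate, which would close to a tetrahydrofuran. The oxygen insertion must move C11 with retention and must not oxidise the enecarbamate.

14 is cut at C9–C10 and C11–C12 into 10 and 13. This removes ring B and four stereocentres in one operation. The forward cycloaddition needs endo, regio- and diene-face selectivity; the last rests on C13 alone.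

10 is cut at C9a–C1 into 4 and 9, a cross-coupling that fixes the E geometry from the boronate. The base must be mild because 10 is acid- and heat-sensitive.

4 comes from 1 through 2; 9 from 5 through 6, 7 and 8; 13 from 11 through 12. All are short, known sequences; the silyl group in 6 is chosen large to sharpen the facial bias in the cycloaddition.

## Other disconnections considered

Alternative 1: The cut runs through ring D at O11–C14 and C14–C13, so that C14 comes from carbon monoxide. In the forward direction the hydroxy alkyne A2 (C11–OH cis to an ethynyl group on C12, rings A, C and E in place) would undergo palladium-catalysed cyclocarbonylation to the α-methylene lactone A1, and hydrogenation of C13=C15 would complete the target.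
- In favour: ring D and C14 arrive in one step at the end, with the pyrrole tolerated. C13 would be set by hydrogen addition to the convex face of the cis-fused bicycle, which places the methyl group on the concave face as required. On this point the alternative is the better plan, because the chosen route relays C13 through a cycloaddition with weak facial bias. It is also better in needing no protecting-group or oxidation-state changes at C14.
- Against: A2 already contains the all-cis C9–C12 tetrad, so the step does nothing for the real problem, and a cis ethynyl/hydroxyl pair must be installed on a crowded ring.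
- Comparison: structurally it solves one ring where the chosen step builds ring B and four centres. Mechanistically, syn alkoxycarbonyl-palladation is as predictable as the endo rule (equal). In steps it is shorter for ring D but longer overall, since the tetrad needs a separate solution.

Alternative 2: The cut is at C10–C11 and O11–C17. In the forward direction an N-heterocyclic carbene would convert the enal of the dialdehyde A4 into a homoenolate, C10 would add to the C11 aldehyde and the alkoxide would acylate C17, giving the lactone-fused tricycle A3.
- In favour: the pyrrole and ring C are present from the start, so there is no late pyrrole synthesis and no stage with C9 next to a carbonyl or imine. On this point it is better than the chosen plan. A3 is the pyrrole counterpart of 15, so the downstream chemistry is equal.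
- Against: C12 in A4 is α to an aldehyde and to the pyrrole and should epimerise under the basic carbene conditions. Only the cis lactone relation of C10 and C11 is intrinsic; their relation to C9 and C12 depends on the folding of a flexible tether. Benzoin and Stetter pathways compete.
- Comparison: it sets two centres with uncertain relay, against four by one rule in the chosen plan. Step count after the key step is about equal; the precursor is longer because C9 and C12 must be made separately.

Alternative 3: The cut is at C10–C16. In the forward direction the bromoacetal A6 would give a primary radical that adds 5-exo to C10 of the pyrrole-conjugated C9=C10 alkene, and the C9 radical would take hydrogen from tributyltin hydride to give the cyclic acetal A5.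
- In favour: the oxygen tether guarantees C16 cis to O11, equal to the guarantee given by the cyclobutenone. A5 is already at the lactol oxidation level, which would save the oxygen-insertion and lactone-reduction steps (better step economy at that stage). The pyrrole is in place.
- Against: C9 would be set by hydrogen-atom transfer to a pyrrole-stabilised radical in a flexible seven-membered ring, with only the new C10 substituent to direct it. A6 needs C11 and C12 set beforehand and a trisubstituted alkene that can isomerise. Stoichiometric tin is required.
- Comparison: it sets two centres, one of them weakly controlled, against four in the chosen plan. Its mechanism is well understood but less stereodefined at C9. It is shorter after the key step but longer before it.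

Key step: step 10

Remarks on the chemistry:
- Atom labels are those defined under "Structural features".
- With the ester carbon of 5 becoming C12 and its hydroxymethyl carbon C14, (R)-5 gives (13S); the ring carbon of (R)-23 becomes (18R).
- C12 is R in 14–34 and S in 35 only because the priorities change when the pyrrole forms.
- The anomeric carbons of 16 and 21, the C=N geometry of 17 and C1 of 31–34 are left undefined because they are lost later.

## Route

Step 1
Reactants: 1 ε-caprolactam
Product: 2 tert-butyl 2-oxoazepane-1-carboxylate
Conditions: Boc2O, DMAP (cat.), Et3N, CH2Cl2, 23 °C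
Reagents that add atoms: di-tert-butyl dicarbonate, CC(C)(C)OC(=O)OC(=O)OC(C)(C)C
Why: DMAP-catalysed N-acylation of a lactam; the carbamate acidifies the α-methylene and stabilises the enol triflate and the amido diene made from it.

Step 2
Reactants: 2 tert-butyl 2-oxoazepane-1-carboxylate
Product: 4 tert-butyl 7-{[(trifluoromethyl)sulfonyl]oxy}-2,3,4,5-tetrahydro-1H-azepine-1-carboxylate, via potassium enolate 3 (not isolated)
Conditions: KN(SiMe3)2, THF, −78 °C; PhNTf2, −78 to −20 °C
Reagents that add atoms: N-phenylbis(trifluoromethanesulfonimide), O=S(=O)(N(c1ccccc1)S(=O)(=O)C(F)(F)F)C(F)(F)F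
Why: Kinetic enolisation of the only enolisable position and O-sulfonylation, the standard entry to lactam-derived enol triflates; the triflate is used promptly because it is heat- and acid-sensitive.

Step 3
Reactants: 5 methyl (R)-3-hydroxy-2-methylpropanoate
Product: 6 methyl (R)-3-[(tert-butyldiphenylsilyl)oxy]-2-methylpropanoate
Conditions: TBDPSCl, imidazole, CH2Cl2, 0 to 23 °C
Reagents that add atoms: tert-butyl(chloro)diphenylsilane, CC(C)(C)[Si](Cl)(c1ccccc1)c1ccccc1
Why: Silylation of a primary alcohol; the large silyl group survives carbonate, hydride and peroxide and makes the silyloxymethyl arm clearly the largest group on C13 for the cycloaddition.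

Step 4
Reactants: 6 methyl (R)-3-[(tert-butyldiphenylsilyl)oxy]-2-methylpropanoate
Product: 7 (R)-3-[(tert-butyldiphenylsilyl)oxy]-2-methylpropanal
Conditions: iBu2AlH (1.05 equiv), CH2Cl2, −78 °C; MeOH quench; used crude
Reagents that add atoms: none
Why: Partial reduction of an ester through the tetrahedral aluminate that is stable at −78 °C; the aldehyde is carried on cold and unpurified to protect its α-centre.

Step 5
Reactants: 7 (R)-3-[(tert-butyldiphenylsilyl)oxy]-2-methylpropanal
Product: 8 (S)-tert-butyl[(2-methylbut-3-yn-1-yl)oxy]diphenylsilane
Conditions: dimethyl (1-diazo-2-oxopropyl)phosphonate, K2CO3, MeOH, 0 to 23 °C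
Reagents that add atoms: dimethyl (1-diazo-2-oxopropyl)phosphonate, COP(=O)(OC)C(=[N+]=[N-])C(C)=O
Why: Ohira–Bestmann alkynylation (Seyferth–Gilbert homologation); the aldehyde carbon becomes C12 and the new carbon C1, and the mild carbonate base at low temperature should leave the α-centre intact (the descriptor changes to S by priority only).

Step 6
Reactants: 8 (S)-tert-butyl[(2-methylbut-3-yn-1-yl)oxy]diphenylsilane
Product: 9 (S,E)-tert-butyl{[2-methyl-4-(4,4,5,5-tetramethyl-1,3,2-dioxaborolan-2-yl)but-3-en-1-yl]oxy}diphenylsilane
Conditions: pinacolborane, Cp2Zr(H)Cl (10 mol %), Et3N (10 mol %), neat, 60 °C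
Reagents that add atoms: pinacolborane, CC1(C)OBOC1(C)C
Why: Zirconium-catalysed syn hydroboration of a terminal alkyne places boron on the terminal carbon and should give only the E-alkenylboronate.

Step 7
Reactants: 4 tert-butyl 7-{[(trifluoromethyl)sulfonyl]oxy}-2,3,4,5-tetrahydro-1H-azepine-1-carboxylate; 9 (S,E)-tert-butyl{[2-methyl-4-(4,4,5,5-tetramethyl-1,3,2-dioxaborolan-2-yl)but-3-en-1-yl]oxy}diphenylsilane
Product: 10 tert-butyl 7-[(1E,3S)-4-[(tert-butyldiphenylsilyl)oxy]-3-methylbut-1-en-1-yl]-2,3,4,5-tetrahydro-1H-azepine-1-carboxylate
Conditions: PdCl2(PPh3)2 (5 mol %), 2 M aq K2CO3, THF, 40 °C, degassed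
Reagents that add atoms: none
Why: Suzuki–Miyaura coupling of a lactam enol triflate with an alkenylboronate, the established route to 2-amido dienes; oxidative addition of zerovalent palladium into C–OTf and transmetalation retain the E geometry, and the carbonate base does not touch C13.

Step 8
Reactants: 11 3-oxocyclobutane-1-carboxylic acid
Product: 12 3-bromocyclobutan-1-one
Conditions: HgO, Br2, MgSO4, CH2Cl2, reflux
Reagents that add atoms: bromine, BrBr
Why: Hunsdiecker-type bromodecarboxylation through the acyl hypobromite and a cyclobutyl radical; this is the documented preparation of this bromoketone.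

Step 9
Reactants: 12 3-bromocyclobutan-1-one
Product: 13 cyclobut-2-en-1-one
Conditions: Bu3N, neat, 23 °C, reduced pressure, product collected in a −78 °C trap and kept as a cold CH2Cl2 solution
Reagents that add atoms: none
Why: β-Elimination of HBr from a β-bromoketone; distilling the enone away from the ammonium salt as it forms limits its polymerisation.

Step 10
Reactants: 10 tert-butyl 7-[(1E,3S)-4-[(tert-butyldiphenylsilyl)oxy]-3-methylbut-1-en-1-yl]-2,3,4,5-tetrahydro-1H-azepine-1-carboxylate; 13 cyclobut-2-en-1-one
Product: 14 (9S,10R,11R,12R,13S) all-cis adduct: N-Boc enecarbamate (C1=C9a) of the azepine-fused cyclohexene, cyclobutanone fused across C10–C11 (C16H2 on C10, C17=O on C11), (S)-1-(tert-butyldiphenylsilyloxy)propan-2-yl on C12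
Conditions: 13 (3 equiv), CH2Cl2 (0.5 M), 23 °C, then 40 °C if needed, dark, acid-free glassware
Reagents that add atoms: none
Why: This is a concerted but asynchronous normal-demand [4+2] cycloaddition in which the carbamate nitrogen raises the HOMO coefficient at C9, so C9 bonds first to the enone β-carbon (C10) and C12 then to the α-carbon (C11), an orientation that the alkyl group on C12 reinforces. The closest known reaction types are thermal Diels–Alder reactions of lactam-derived 2-amido dienes and cycloadditions of cyclobutenone as a strained, endo-selective dienophile. Ring B is closed by intermolecular suprafacial–suprafacial [4+2] addition, while the four-membered ring is carried in intact and ring C is not touched. C9 and C12 are set relative to each other by suprafacial addition to the s-cis diene in which C8 and C13 are both outside groups, C10 and C11 are cis because the ring dienophile adds on one face, and the endo orientation (C16 and C17 under the diene) relates the two pairs so that the four hydrogens are all cis. The absolute sense is set by C13: in the favoured rotamer C13–H lies in the diene plane next to C1–H, the bulky silyloxymethyl group stands anti to the incoming dienophile, and the dienophile passes the methyl group, which for the (13S) diene leads to 9S,10R,11R,12R. Endo selectivity should be secured by the small rigid enone and its carbonyl overlap with the diene, regioselectivity by the two substituent effects acting in the same direction, and chemoselectivity by neutral conditions that keep the enecarbamate and the cyclobutanone intact. Diene-face selectivity rests only on C13 and is the least certain requirement.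

Step 11
Reactants: 14 (9S,10R,11R,12R,13S) all-cis cyclobutanone adduct
Product: 15 (9S,10R,11R,12R,13S) γ-lactone C10–C16H2–C17(=O)–O–C11 fused to ring B, enecarbamate and silyl ether unchanged
Conditions: 30 % aq H2O2, aq NaOH (0.3 equiv), THF/MeOH, 0 °C; pH 6 phosphate buffer
Reagents that add atoms: hydrogen peroxide, OO
Why: Baeyer–Villiger oxidation of a strained cyclobutanone by nucleophilic hydroperoxide; the more substituted C11 migrates with retention, which fixes O11 cis to C16, and a nucleophilic oxidant does not epoxidise the electron-rich enecarbamate.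

Step 12
Reactants: 15 (9S,10R,11R,12R,13S) γ-lactone
Product: 16 (9S,10R,11R,12R,13S) lactol (C17 hemiacetal, anomers)
Conditions: iBu2AlH (1.2 equiv), CH2Cl2, −78 °C
Reagents that add atoms: none
Why: Half-reduction of a γ-lactone to the lactol at −78 °C, where the carbamate and the silyl ether are inert.

Step 13
Reactants: 16 (9S,10R,11R,12R,13S) lactol
Product: 17 (9S,10R,11R,12R,13S) hydroxy tosylhydrazone (C11–OH; C10–CH2–CH=N–NHTs)
Conditions: TsNHNH2, THF, 4 Å molecular sieves, 45 °C
Reagents that add atoms: p-toluenesulfonyl hydrazide, Cc1ccc(cc1)S(=O)(=O)NN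
Why: The lactol reacts through its open hydroxy-aldehyde form to give the sulfonylhydrazone without added acid, so the enecarbamate is not hydrolysed.

Step 14
Reactants: 17 (9S,10R,11R,12R,13S) hydroxy tosylhydrazone
Product: 19 (9S,10R,11R,12R,13S) 10-ethyl-11-hydroxy enecarbamate silyl ether, via tosylhydrazine 18 (not isolated)
Conditions: catecholborane (3 equiv), CHCl3, 0 to 23 °C; NaOAc·3H2O, reflux
Reagents that add atoms: none
Why: Tosylhydrazone deoxygenation: hydride adds to C=N, then loss of sulfinate and dinitrogen leaves the C17 methyl group. No alkoxide and sulfonate leaving group are present together, so tetrahydrofuran closure onto O11 is avoided, and uncatalysed catecholborane does not hydroborate the enecarbamate.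

Step 15
Reactants: 19 (9S,10R,11R,12R,13S) 10-ethyl-11-hydroxy enecarbamate silyl ether
Product: 20 (9S,10R,11R,12R,13S) diol (C11–OH, C14–OH)
Conditions: Bu4NF, THF, 0 to 23 °C
Reagents that add atoms: none
Why: Fluoride cleavage of the silyl ether; no other group is fluoride- or base-labile.

Step 16
Reactants: 20 (9S,10R,11R,12R,13S) diol
Product: 22 (9S,10R,11R,12R,13S) ring D lactone enecarbamate, via lactol 21 (not isolated)
Conditions: nPr4N[RuO4] (5 mol %), N-methylmorpholine N-oxide (3 equiv), 4 Å molecular sieves, CH2Cl2, 23 °C
Reagents that add atoms: none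
Why: Ley–Griffith oxidation of a 1,4-diol: the primary alcohol is oxidised first, the aldehyde is trapped by the cis C11–OH as a lactol, and the lactol is oxidised to the lactone. The neutral medium does not enolise C13, and the cis fusion follows from O11 and C13 being on the same face.

Step 17
Reactants: 23 (R)-5-oxotetrahydrofuran-2-carboxylic acid
Product: 24 tert-butyl (R)-5-oxotetrahydrofuran-2-carboxylate
Conditions: tert-butyl 2,2,2-trichloroacetimidate, BF3·OEt2 (cat.), CH2Cl2/cyclohexane, 23 °C
Reagents that add atoms: tert-butyl 2,2,2-trichloroacetimidate, CC(C)(C)OC(=N)C(Cl)(Cl)Cl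
Why: Acid-catalysed tert-butylation through the imidate; no base is present, so the centre that becomes C18 is not at risk.

Step 18
Reactants: 24 tert-butyl (R)-5-oxotetrahydrofuran-2-carboxylate
Product: 26 tert-butyl (2R,4S)-4-methyl-5-oxotetrahydrofuran-2-carboxylate, via lithium enolate 25 (not isolated)
Conditions: LiN(SiMe3)2 (1.0 equiv), THF, −78 °C; MeI, −78 to −45 °C
Reagents that add atoms: iodomethane, CI
Why: Lactone enolate alkylation: the lactone α-methylene is more acidic than the α-oxygenated ester C–H (as in pyroglutamate enolate chemistry), and iodomethane should approach anti to the bulky ester, giving the trans (20S) isomer.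

Step 19
Reactants: 26 tert-butyl (2R,4S)-4-methyl-5-oxotetrahydrofuran-2-carboxylate
Product: 27 (2R,4S)-4-methyl-5-oxotetrahydrofuran-2-carboxylic acid
Conditions: CF3CO2H/CH2Cl2 (1:3), 23 °C
Reagents that add atoms: none
Why: Acidolysis of a tert-butyl ester; the lactone and both stereocentres are stable to acid.

Step 20
Reactants: 27 (2R,4S)-4-methyl-5-oxotetrahydrofuran-2-carboxylic acid
Product: 30 (3S,5R)-5-(2-bromoacetyl)-3-methyloxolan-2-one, via acid chloride 28 (not isolated), via diazoketone 29 (not isolated)
Conditions: (COCl)2, DMF (cat.), CH2Cl2, 0 to 23 °C, evaporate; CH2N2 (2.5 equiv), Et2O, 0 °C; 48 % aq HBr, 0 °C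
Reagents that add atoms: diazomethane, C=[N+]=[N-]; hydrogen bromide, Br
Why: Acylation of diazomethane by the acid chloride followed by hydrobromination of the diazoketone, the standard acid-to-bromomethyl-ketone sequence; it runs without base, so C18 and C20 keep their configuration.

Step 21
Reactants: 22 (9S,10R,11R,12R,13S) ring D lactone enecarbamate; 30 (3S,5R)-5-(2-bromoacetyl)-3-methyloxolan-2-one
Product: 32 (9S,10R,11R,12R,13S,18R,20S) Boc-amino 1,4-diketone (C9a=O, C1–CH2–C3(=O)–C18, 4-(Boc-amino)butyl on C9), via hemiaminal 31 (not isolated)
Conditions: 30 (1.5 equiv), fac-Ir(ppy)3 (1 mol %), K2HPO4 (2 equiv), MeCN/H2O (9:1), blue LEDs (450 nm), 23 °C, degassed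
Reagents that add atoms: water, O
Why: Photoredox radical-polar crossover alkylation of an enecarbamate, known for enamides and enecarbamates with α-bromocarbonyl compounds: the excited trivalent iridium complex reduces 30 to an electrophilic α-keto radical that adds to the electron-rich C1, the α-amido radical is oxidised to the N-acyliminium ion, water captures it, and the hemiaminal opens to the C9a ketone. No base stronger than phosphate is present, so C9, C13, C18 and C20 should not enolise, and the new centre at C1 is lost in the next step.

Step 22
Reactants: 32 (9S,10R,11R,12R,13S,18R,20S) Boc-amino 1,4-diketone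
Product: 35 epibisdehydroneotuberostemonine J (9S,10R,11R,12S,13S,18R,20S), via primary amine 33 (not isolated), via cyclic imine 34 (not isolated)
Conditions: CF3CO2H/CH2Cl2 (1:4), 0 °C; evaporate; NaOAc, AcOH/EtOH (1:10), 23 to 40 °C
Reagents that add atoms: none
Why: Boc acidolysis followed by an intramolecular Paal–Knorr condensation: the freed amine closes ring C on the C9a ketone, the imine nitrogen adds to the C3 ketone, and two dehydrations give the pyrrole. Buffered acetic acid near room temperature is chosen so that ring closure outruns enolisation at C9 and C18; no stereocentre is formed.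

## Compound list

1 | ε-caprolactam | O=C1CCCCCN1 | starting material
2 | tert-butyl 2-oxoazepane-1-carboxylate | CC(C)(C)OC(=O)N1CCCCCC1=O | intermediate
3 | potassium enolate of 2 | CC(C)(C)OC(=O)N1CCCCC=C1[O-].[K+] | intermediate
4 | tert-butyl 7-{[(trifluoromethyl)sulfonyl]oxy}-2,3,4,5-tetrahydro-1H-azepine-1-carboxylate | CC(C)(C)OC(=O)N1CCCCC=C1OS(=O)(=O)C(F)(F)F | intermediate
5 | methyl (R)-3-hydroxy-2-methylpropanoate | COC(=O)[C@H](C)CO | starting material
6 | methyl (R)-3-[(tert-butyldiphenylsilyl)oxy]-2-methylpropanoate | COC(=O)[C@H](C)CO[Si](c1ccccc1)(c1ccccc1)C(C)(C)C | intermediate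
7 | (R)-3-[(tert-butyldiphenylsilyl)oxy]-2-methylpropanal | O=C[C@H](C)CO[Si](c1ccccc1)(c1ccccc1)C(C)(C)C | intermediate
8 | (S)-tert-butyl[(2-methylbut-3-yn-1-yl)oxy]diphenylsilane | C#C[C@H](C)CO[Si](c1ccccc1)(c1ccccc1)C(C)(C)C | intermediate
9 | (S,E)-tert-butyl{[2-methyl-4-(4,4,5,5-tetramethyl-1,3,2-dioxaborolan-2-yl)but-3-en-1-yl]oxy}diphenylsilane | CC1(C)OB(/C=C/[C@H](C)CO[Si](c2ccccc2)(c2ccccc2)C(C)(C)C)OC1(C)C | intermediate
10 | tert-butyl 7-[(1E,3S)-4-[(tert-butyldiphenylsilyl)oxy]-3-methylbut-1-en-1-yl]-2,3,4,5-tetrahydro-1H-azepine-1-carboxylate | CC(C)(C)OC(=O)N1CCCCC=C1/C=C/[C@H](C)CO[Si](c1ccccc1)(c1ccccc1)C(C)(C)C | intermediate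
11 | 3-oxocyclobutane-1-carboxylic acid | O=C1CC(C1)C(=O)O | starting material
12 | 3-bromocyclobutan-1-one | O=C1CC(Br)C1 | intermediate
13 | cyclobut-2-en-1-one | O=C1C=CC1 | intermediate
14 | (9S,10R,11R,12R,13S) all-cis cyclobutanone-fused enecarbamate adduct | O=C1C[C@H]2[C@@H]1[C@@H]([C@H](C)CO[Si](c1ccccc1)(c1ccccc1)C(C)(C)C)C=C1N(C(=O)OC(C)(C)C)CCCC[C@H]12 | intermediate
15 | (9S,10R,11R,12R,13S) γ-lactone (O11–C17) | O=C1C[C@H]2[C@@H](O1)[C@@H]([C@H](C)CO[Si](c1ccccc1)(c1ccccc1)C(C)(C)C)C=C1N(C(=O)OC(C)(C)C)CCCC[C@H]12 | intermediate
16 | (9S,10R,11R,12R,13S) lactol | OC1C[C@H]2[C@@H](O1)[C@@H]([C@H](C)CO[Si](c1ccccc1)(c1ccccc1)C(C)(C)C)C=C1N(C(=O)OC(C)(C)C)CCCC[C@H]12 | intermediate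
17 | (9S,10R,11R,12R,13S) hydroxy tosylhydrazone | Cc1ccc(cc1)S(=O)(=O)NN=CC[C@H]1[C@@H](O)[C@@H]([C@H](C)CO[Si](c2ccccc2)(c2ccccc2)C(C)(C)C)C=C2N(C(=O)OC(C)(C)C)CCCC[C@H]21 | intermediate
18 | (9S,10R,11R,12R,13S) N-alkyl-N'-tosylhydrazine | Cc1ccc(cc1)S(=O)(=O)NNCC[C@H]1[C@@H](O)[C@@H]([C@H](C)CO[Si](c2ccccc2)(c2ccccc2)C(C)(C)C)C=C2N(C(=O)OC(C)(C)C)CCCC[C@H]21 | intermediate
19 | (9S,10R,11R,12R,13S) 10-ethyl-11-hydroxy enecarbamate silyl ether | CC[C@H]1[C@@H](O)[C@@H]([C@H](C)CO[Si](c2ccccc2)(c2ccccc2)C(C)(C)C)C=C2N(C(=O)OC(C)(C)C)CCCC[C@H]21 | intermediate
20 | (9S,10R,11R,12R,13S) diol | CC[C@H]1[C@@H](O)[C@@H]([C@H](C)CO)C=C2N(C(=O)OC(C)(C)C)CCCC[C@H]21 | intermediate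
21 | (9S,10R,11R,12R,13S) ring D lactol | CC[C@H]1[C@H]2OC(O)[C@@H](C)[C@H]2C=C2N(C(=O)OC(C)(C)C)CCCC[C@H]21 | intermediate
22 | (9S,10R,11R,12R,13S) ring D lactone enecarbamate | CC[C@H]1[C@H]2OC(=O)[C@@H](C)[C@H]2C=C2N(C(=O)OC(C)(C)C)CCCC[C@H]21 | intermediate
23 | (R)-5-oxotetrahydrofuran-2-carboxylic acid | OC(=O)[C@H]1CCC(=O)O1 | starting material
24 | tert-butyl (R)-5-oxotetrahydrofuran-2-carboxylate | CC(C)(C)OC(=O)[C@H]1CCC(=O)O1 | intermediate
25 | lithium enolate of 24 | CC(C)(C)OC(=O)[C@H]1CC=C([O-])O1.[Li+] | intermediate
26 | tert-butyl (2R,4S)-4-methyl-5-oxotetrahydrofuran-2-carboxylate | CC(C)(C)OC(=O)[C@H]1C[C@H](C)C(=O)O1 | intermediate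
27 | (2R,4S)-4-methyl-5-oxotetrahydrofuran-2-carboxylic acid | OC(=O)[C@H]1C[C@H](C)C(=O)O1 | intermediate
28 | (2R,4S)-4-methyl-5-oxotetrahydrofuran-2-carbonyl chloride | ClC(=O)[C@H]1C[C@H](C)C(=O)O1 | intermediate
29 | (3S,5R)-5-(2-diazoacetyl)-3-methyloxolan-2-one | [N-]=[N+]=CC(=O)[C@H]1C[C@H](C)C(=O)O1 | intermediate
30 | (3S,5R)-5-(2-bromoacetyl)-3-methyloxolan-2-one | BrCC(=O)[C@H]1C[C@H](C)C(=O)O1 | intermediate
31 | (9S,10R,11R,12R,13S,18R,20S) C9a hemiaminal | CC[C@H]1[C@H]2OC(=O)[C@@H](C)[C@H]2C(CC(=O)[C@H]2C[C@H](C)C(=O)O2)C2(O)N(C(=O)OC(C)(C)C)CCCC[C@H]21 | intermediate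
32 | (9S,10R,11R,12R,13S,18R,20S) Boc-amino 1,4-diketone | CC[C@H]1[C@H]2OC(=O)[C@@H](C)[C@H]2C(CC(=O)[C@H]2C[C@H](C)C(=O)O2)C(=O)[C@H]1CCCCNC(=O)OC(C)(C)C | intermediate
33 | (9S,10R,11R,12R,13S,18R,20S) amino 1,4-diketone | CC[C@H]1[C@H]2OC(=O)[C@@H](C)[C@H]2C(CC(=O)[C@H]2C[C@H](C)C(=O)O2)C(=O)[C@H]1CCCCN | intermediate
34 | (9S,10R,11R,12R,13S,18R,20S) seven-membered cyclic imine | CC[C@H]1[C@H]2OC(=O)[C@@H](C)[C@H]2C(CC(=O)[C@H]2C[C@H](C)C(=O)O2)C2=NCCCC[C@H]21 | intermediate
35 | epibisdehydroneotuberostemonine J (9S,10R,11R,12S,13S,18R,20S) | CC[C@H]1[C@H]2OC(=O)[C@@H](C)[C@H]2c2cc([C@H]3C[C@H](C)C(=O)O3)n3c2[C@H]1CCCC3 | target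

## Step count and least certain steps

Total step count: 22. Longest linear sequence: 14 steps (steps 3–7, 10–16, 21 and 22, from 5 to 35).

Key step (step 10). The most likely failure is poor discrimination between the two diene faces. The only control element is an allylic stereocentre on an E-alkene, and the rotamer with C13–H in the plane and the one with the methyl group in the plane are close in energy. Polymerisation of 13 is a second loss pathway. The fallback replaces steric bias by a directing interaction. It sets out from 10, which is desilylated with Bu4NF to the dienol F1. The cycloaddition of F1 with 13 is then run in a non-polar solvent, where a hydrogen bond from the C14 hydroxyl to the endo carbonyl should hold the dienophile on the face that places the hydroxymethyl arm next to it and the methyl group anti. For the (13S) diene this is the same face as required. The hydroxy adduct F2 is resilylated (TBDPSCl, imidazole) and the route is rejoined at 14.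

Step 21. The cation formed after radical addition and oxidation may lose the C9 proton instead of being captured by water, which moves the double bond to C9=C9a and scrambles C9. Alternatively, addition to the hindered C1 may be slower than simple reduction of 30. The fallback changes from a radical to a metal-carbene mechanism. It sets out from 22 and from 29, which is isolated for this purpose. Slow addition of 29 to 22 with Rh2(OAc)4 in CH2Cl2 should give the aminocyclopropyl ketone F3. Mild aqueous acid then opens the donor–acceptor cyclopropane in a water-rich medium to the 1,4-dicarbonyl compound, rejoining the route at 32.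

Step 22. Epimerisation at C9 is the main danger. While C9a is a ketone or imine carbon, C9–H is enolisable, and the C9 epimer relieves the crowding of the all-cis ring. Enolisation at C18 and acid-induced furan formation are lesser risks. The fallback keeps C9a saturated until aromatisation. It sets out from 22 and 30: a reductive Giese addition (Bu3SnH, AIBN, benzene, 80 °C) gives the N-Boc azepane γ-keto adduct F4, in which C9a carries hydrogen. Boc removal (CF3CO2H, then NaHCO3) lets the secondary amine condense with the C3 ketone to the bicyclic pyrroline F5. Dehydrogenation with MnO2 in CH2Cl2 aromatises it, coming back to the route at 35.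

Step 18. The trans/cis selectivity of the methylation may be modest because the ester is only a medium-sized directing group, and over-methylation or loss of configuration at the ester-bearing carbon is possible with excess base. The fallback uses a larger, non-enolisable directing group. It sets out from 23: BH3·SMe2 reduces the acid to (R)-5-(hydroxymethyl)oxolan-2-one F6, and tritylation (TrCl, pyridine) gives the trityl ether F7. Alkylation with LiN(iPr)2 and MeI at −78 °C, anti to the trityloxymethyl group, gives the trans lactone F8. Aqueous acetic acid removes the trityl group to give the alcohol F9, and RuCl3 (cat.)/NaIO4 oxidises the primary alcohol, returning to the route at 27.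

## Further compounds

F1 | step 10 | tert-butyl 7-[(1E,3S)-4-hydroxy-3-methylbut-1-en-1-yl]-2,3,4,5-tetrahydro-1H-azepine-1-carboxylate | CC(C)(C)OC(=O)N1CCCCC=C1/C=C/[C@H](C)CO
F2 | step 10 | (9S,10R,11R,12R,13S) hydroxy adduct (14 with free C14–OH) | O=C1C[C@H]2[C@@H]1[C@@H]([C@H](C)CO)C=C1N(C(=O)OC(C)(C)C)CCCC[C@H]12
F3 | step 21 | aminocyclopropyl ketone (cyclopropane C1–C2–C9a, acyl on C2; new centres undefined) | CC[C@H]1[C@H]2OC(=O)[C@@H](C)[C@H]2C2C(C(=O)[C@H]3C[C@H](C)C(=O)O3)C23N(C(=O)OC(C)(C)C)CCCC[C@@H]13
F4 | step 22 | N-Boc azepane γ-keto adduct (C9a–H; C1 and C9a undefined) | CC[C@H]1[C@H]2OC(=O)[C@@H](C)[C@H]2C(CC(=O)[C@H]2C[C@H](C)C(=O)O2)C2N(C(=O)OC(C)(C)C)CCCC[C@H]21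
F5 | step 22 | bicyclic pyrroline (N4–C3=C2 enamine; C1 and C9a undefined) | CC[C@H]1[C@H]2OC(=O)[C@@H](C)[C@H]2C2C=C([C@H]4C[C@H](C)C(=O)O4)N3CCCC[C@@H]1C23
F6 | step 18 | (R)-5-(hydroxymethyl)oxolan-2-one | OC[C@H]1CCC(=O)O1
F7 | step 18 | (R)-5-[(triphenylmethoxy)methyl]oxolan-2-one | C(OC[C@H]1CCC(=O)O1)(c1ccccc1)(c1ccccc1)c1ccccc1
F8 | step 18 | (3S,5R)-3-methyl-5-[(triphenylmethoxy)methyl]oxolan-2-one | C(OC[C@H]1C[C@H](C)C(=O)O1)(c1ccccc1)(c1ccccc1)c1ccccc1
F9 | step 18 | (3S,5R)-5-(hydroxymethyl)-3-methyloxolan-2-one | OC[C@H]1C[C@H](C)C(=O)O1
A1 | alternative 1 | α-methylene lactone (13,15-didehydro target) | CC[C@H]1[C@H]2OC(=O)C(=C)[C@H]2c2cc([C@H]3C[C@H](C)C(=O)O3)n3c2[C@H]1CCCC3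
A2 | alternative 1 | 11-hydroxy-12-ethynyl tricycle bearing ring E | CC[C@H]1[C@@H](O)[C@@H](C#C)c2cc([C@H]3C[C@H](C)C(=O)O3)n3c2[C@H]1CCCC3
A3 | alternative 2 | ring B tricycle with temporary C17 lactone across C10–C11 | O=C1C[C@H]2[C@@H](O1)[C@@H]([C@H](C)CO[Si](C)(C)C(C)(C)C)c1ccn3CCCC[C@@H]2c13
A4 | alternative 2 | pyrrolo-azepane dialdehyde (E-enal on C9, C11 aldehyde on C12) | O=C/C=C/[C@@H]1CCCCn2ccc([C@@H](C=O)[C@H](C)CO[Si](C)(C)C(C)(C)C)c12
A5 | alternative 3 | cis-fused cyclic ethyl acetal | CCOC1C[C@H]2[C@@H](O1)[C@@H]([C@H](C)CO[Si](C)(C)C(C)(C)C)c1ccn3CCCC[C@@H]2c13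
A6 | alternative 3 | O11 bromoacetal of the C9=C10 alkene | CCOC(CBr)O[C@@H]1C=C2CCCCn3ccc(c23)[C@@H]1[C@H](C)CO[Si](C)(C)C(C)(C)C
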